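The route rests on taking apart the cyclobutane bond C1–C2 (the CH next to the C11 ketone and the methyl-bearing quaternary carbon) together with C3–C4 by an intramolecular de Mayo reaction. The feature used is the 1,5-relation of the C11 ketone and the C4 oxygen across C1–C2–C3. Irradiation of the enolised bicyclic β-diketone 12, whose axial isopropenyl group sits over the enol carbon, should form C1–C2 and C3–C4. Cleavage of the old C1–C4 bond of the strained cyclobutanol then delivers the cyclobutane, the bicyclo[3.1.1]heptane and the seven-membered ring (C1–C7) in one operation. Oxygenation at C3 and two esterifications finish the synthesis.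

Key step: step 9

Remark: locants follow the tricyclo[5.4.0.0^{2,8}]undecane numbering of the target throughout, also for the monocyclic and bicyclic precursors (C1 CH next to the ketone, C2 CMe, C3 CH–O-acyl, C4 CH–O-angeloyl, C5 CH–OH, C6 CMe2, C7 and C8 cyclobutane CH, C9 =CMe, C10 =CH, C11 C=O); the esters are read from the structure as the (2R)-2-methylbutanoate at C3 and the (Z)-2-methylbut-2-enoate (angelate) at C4.

Step 1
Reactants: 1 (S)-pantolactone
Product: 2 (3S)-3-[(tert-butyldimethylsilyl)oxy]-4,4-dimethyloxolan-2-one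
Conditions: TBSCl, imidazole, DMF, rt
Reagents that add atoms: tert-butyldimethylsilyl chloride, CC(C)(C)[Si](C)(C)Cl
Why: Imidazole-promoted silylation protects the only hydroxyl; the stereocentre (later C5) is untouched and its silyl ether later blocks one face of the seven-membered ring.

Step 2
Reactants: 2 (3S)-3-[(tert-butyldimethylsilyl)oxy]-4,4-dimethyloxolan-2-one
Product: 3 (2S)-2-[(tert-butyldimethylsilyl)oxy]-4-hydroxy-N-methoxy-N,3,3-trimethylbutanamide
Conditions: MeNHOMe·HCl, i-PrMgCl, THF, −20 → 0 °C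
Reagents that add atoms: N,O-dimethylhydroxylamine hydrochloride, CNOC.Cl
Why: Weinreb amide formation by aminolysis of the lactone with the magnesium amide opens the ring at the acyl carbon and frees the neopentyl primary alcohol; the tertiary amide should not relactonise under the cold basic conditions and is oxidised without delay.

Step 3
Reactants: 3 (2S)-2-[(tert-butyldimethylsilyl)oxy]-4-hydroxy-N-methoxy-N,3,3-trimethylbutanamide
Product: 4 (2S)-2-[(tert-butyldimethylsilyl)oxy]-N-methoxy-N,3,3-trimethyl-4-oxobutanamide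
Conditions: Dess–Martin periodinane, CH2Cl2, 0 °C → rt
Reagents that add atoms: none
Why: Dess–Martin oxidation of the primary alcohol; the aldehyde has a quaternary α-carbon and cannot enolise.

Step 4
Reactants: 4 (2S)-2-[(tert-butyldimethylsilyl)oxy]-N-methoxy-N,3,3-trimethyl-4-oxobutanamide; 5 1-(triphenylphosphoranylidene)propan-2-one
Product: 6 (2S,4E)-2-[(tert-butyldimethylsilyl)oxy]-N-methoxy-N,3,3-trimethyl-6-oxohept-4-enamide
Conditions: toluene, 100 °C
Reagents that add atoms: none
Why: Wittig olefination with a stabilised ylide should give the (E)-enone, heating compensating for the hindered neopentyl aldehyde.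

Step 5
Reactants: 6 (2S,4E)-2-[(tert-butyldimethylsilyl)oxy]-N-methoxy-N,3,3-trimethyl-6-oxohept-4-enamide
Product: 7 (2S,4E)-2,6-bis[(tert-butyldimethylsilyl)oxy]-N-methoxy-N,3,3-trimethylhepta-4,6-dienamide
Conditions: TBSOTf, Et3N, CH2Cl2, 0 °C
Reagents that add atoms: tert-butyldimethylsilyl trifluoromethanesulfonate, CC(C)(C)[Si](C)(C)OS(=O)(=O)C(F)(F)F
Why: Soft enolisation and O-silylation of the methyl ketone gives the 2-silyloxy diene; the α-hydrogen of the Weinreb amide is not acidic enough to react.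

Step 6
Reactants: 7 (2S,4E)-2,6-bis[(tert-butyldimethylsilyl)oxy]-N-methoxy-N,3,3-trimethylhepta-4,6-dienamide; 8 (E)-pent-3-en-2-one
Product: 9 (2S)-3-[(1R,5R,6S)-6-acetyl-3-[(tert-butyldimethylsilyl)oxy]-5-methylcyclohex-2-en-1-yl]-2-[(tert-butyldimethylsilyl)oxy]-N-methoxy-N,3-dimethylbutanamide
Conditions: B-(o-tolyl)oxazaborolidine of α,α-diphenylprolinol activated with Tf2NH (20 mol %, the antipode that exposes the Cα-Re face of 8), CH2Cl2, −78 → −40 °C
Reagents that add atoms: none
Why: Diels–Alder reaction in which the CH2 terminus of the 2-silyloxy diene bonds to the enone β-carbon and the substituted terminus to its α-carbon; the endo transition state with (E)-diene and (E)-dienophile sets the side chain at C7 cis to the acetyl group at C8 and the C9 methyl trans to it, and the chiral Lewis acid selects the enone face because the remote C5 stereocentre has little influence (a facial diastereomer, if formed, is removed by chromatography).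

Step 7
Reactants: 9 (2S)-3-[(1R,5R,6S)-6-acetyl-3-[(tert-butyldimethylsilyl)oxy]-5-methylcyclohex-2-en-1-yl]-2-[(tert-butyldimethylsilyl)oxy]-N-methoxy-N,3-dimethylbutanamide
Product: 10 (2S)-2-[(tert-butyldimethylsilyl)oxy]-3-[(1S,5R,6S)-3-[(tert-butyldimethylsilyl)oxy]-5-methyl-6-(prop-1-en-2-yl)cyclohex-2-en-1-yl]-N-methoxy-N,3-dimethylbutanamide
Conditions: Cp2Ti(μ-CH2)(μ-Cl)AlMe2 (Tebbe reagent), pyridine (cat.), THF/toluene, −40 → 0 °C
Reagents that add atoms: Tebbe reagent, C[Al-]1(C)C[Ti](C2C=CC=C2)(C2C=CC=C2)[Cl+]1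
Why: Tebbe methylenation is non-basic, so the hindered and epimerisable methyl ketone should become the isopropenyl group without loss of the C8 configuration, faster than the amide reacts and without touching the silyl enol ether.

Step 8
Reactants: 10 (2S)-2-[(tert-butyldimethylsilyl)oxy]-3-[(1S,5R,6S)-3-[(tert-butyldimethylsilyl)oxy]-5-methyl-6-(prop-1-en-2-yl)cyclohex-2-en-1-yl]-N-methoxy-N,3-dimethylbutanamide
Product: 12 (2S,3aR,4S,5R)-2-[(tert-butyldimethylsilyl)oxy]-1-hydroxy-3,3,5-trimethyl-4-(prop-1-en-2-yl)-2,3,3a,4,5,6-hexahydro-7H-inden-7-one (chelated C4 enol of the bicyclic 4,11-dione), via tetrabutylammonium enolate 11 (not isolated)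
Conditions: Bu4NF (TBAF, 1.2 equiv), THF, −40 °C → rt; 1 M HCl work-up
Reagents that add atoms: none
Why: Fluoride cleaves the silyl enol ether far faster than the hindered alkyl silyl ether and releases the C1 enolate regiospecifically, which should acylate on the Weinreb amide in a Dieckmann-type Claisen condensation (5-exo-trig) to the β-diketone, kept as its enolate until work-up so that C5 does not epimerise.

Step 9
Reactants: 12 (2S,3aR,4S,5R)-2-[(tert-butyldimethylsilyl)oxy]-1-hydroxy-3,3,5-trimethyl-4-(prop-1-en-2-yl)-2,3,3a,4,5,6-hexahydro-7H-inden-7-one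
Product: 14 (1R,2R,5S,7S,8S,9R)-5-[(tert-butyldimethylsilyl)oxy]-2,6,6,9-tetramethyltricyclo[5.4.0.0^{2,8}]undecane-4,11-dione, via cyclobutanol photoadduct 13 (not isolated)
Conditions: hν (medium-pressure Hg lamp, Pyrex, λ > 300 nm), degassed cyclohexane, 15 °C; then K2CO3 (cat.), MeOH, 0 °C
Reagents that add atoms: none
Why: Excitation of the chelated enol of 12 (chromophore O=C11–C1=C4–OH) is expected to give an intramolecular [2+2] cycloaddition with the isopropenyl group, C4 bonding to the CH2 carbon C3 (six-membered, leaving a tertiary C2 radical and an α-keto C1 radical) and the diradical then collapsing by C1–C2 bonding, after which the cyclobutanol 13, a β-hydroxy ketone, opens by retro-aldol cleavage of the old C1–C4 bond; the closest known reaction type is the intramolecular de Mayo reaction of enolised 1,3-diketones with tethered alkenes. The cyclobutane C1–C2–C8–C7 is closed by the C1–C2 bond in the straight (parallel) mode of a 1,5-diene, C2 bridging C8 and C1 across ring A to the bicyclo[3.1.1]heptane, the second cyclobutane C1–C2–C3–C4 is temporary, and the seven-membered ring C1–C7 arises by two-carbon expansion of the five-membered ring when C1–C4 breaks. C1 and C2 are the only new stereocentres and are fixed by C7 and C8, because the one-carbon bridge can form only on the face of ring A that carries the isopropenyl group and the bridgehead C1 can take up its hydrogen only from outside the cage. The step needs the straight and not the crossed mode and addition across C1=C4 and not C1=C11: a crossed adduct would have to span a bicyclo[2.1.1]hexane bridgehead (C1) and C8 with the three-carbon bridge of ring A, which is geometrically impossible, so a C1–C3 diradical can only revert, while the fused five-membered ring holds C6 pseudo-equatorial and hence the cis isopropenyl group axial with C2 above C1, and the CH2 carbon turns outward over C4 because the inward rotamer meets the axial hydrogen at C10. Because C1 becomes a bridgehead, the C11 carbonyl is poorly aligned with the breaking C1–C4 bond, so the opening is driven mainly by the strain of the bicyclo[2.2.0]hexane unit and is completed with catalytic base in cold methanol, kept brief so that 14 does not enolise at C3. Pyrex-filtered light and a non-polar solvent keep the hydrogen-bonded enol as the absorbing species and limit Norrish cleavage of the product ketones.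

Step 10
Reactants: 14 (1R,2R,5S,7S,8S,9R)-5-[(tert-butyldimethylsilyl)oxy]-2,6,6,9-tetramethyltricyclo[5.4.0.0^{2,8}]undecane-4,11-dione
Product: 15 (1R,2R,5S,7S,8R)-5-[(tert-butyldimethylsilyl)oxy]-2,6,6,9-tetramethyltricyclo[5.4.0.0^{2,8}]undec-9-ene-4,11-dione
Conditions: IBX, DMSO, 70 °C
Reagents that add atoms: none
Why: IBX dehydrogenation of a ketone via its enol can give an enone only at C11 (C10=C9), since C1 is a bridgehead and the C4 ketone has no β-hydrogen (C2 and C6 are quaternary); the C9 stereocentre is removed here.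

Step 11
Reactants: 15 (1R,2R,5S,7S,8R)-5-[(tert-butyldimethylsilyl)oxy]-2,6,6,9-tetramethyltricyclo[5.4.0.0^{2,8}]undec-9-ene-4,11-dione
Product: 16 (1R,2S,5S,7S,8R)-5-[(tert-butyldimethylsilyl)oxy]-2,6,6,9-tetramethyl-4-[(trimethylsilyl)oxy]tricyclo[5.4.0.0^{2,8}]undeca-3,9-dien-11-one
Conditions: LiN(i-Pr)2 (LDA) premixed with TMSCl, THF, −78 °C
Reagents that add atoms: trimethylsilyl chloride, C[Si](C)(C)Cl
Why: Kinetic deprotonation at the C3 methylene of the saturated ketone with in situ O-silylation (the enone has no α'-hydrogen, its γ-deprotonation is slow and C5–H is shielded by the silyl ether); the internal quench keeps the lithium enolate short-lived, since it could open the cyclobutane by retro-Michael cleavage.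

Step 12
Reactants: 16 (1R,2S,5S,7S,8R)-5-[(tert-butyldimethylsilyl)oxy]-2,6,6,9-tetramethyl-4-[(trimethylsilyl)oxy]tricyclo[5.4.0.0^{2,8}]undeca-3,9-dien-11-one
Product: 19 (1R,2R,3S,5S,7S,8R)-5-[(tert-butyldimethylsilyl)oxy]-3-hydroxy-2,6,6,9-tetramethyltricyclo[5.4.0.0^{2,8}]undec-9-ene-4,11-dione, via silyloxy epoxide 17 (not isolated), via α-silyloxy ketone 18 (not isolated)
Conditions: mCPBA, CH2Cl2, −20 °C; then aq. citric acid, THF, rt
Reagents that add atoms: 3-chloroperbenzoic acid, OOC(=O)c1cccc(Cl)c1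
Why: Rubottom oxidation: mCPBA should epoxidise the electron-rich silyl enol ether on the face anti to the C5 silyl ether, silyl migration gives the α-silyloxy ketone and mild acid frees the C3 hydroxyl on the face that the C4 oxygen will later share; the electron-poor enone is not epoxidised.

Step 13
Reactants: 19 (1R,2R,3S,5S,7S,8R)-5-[(tert-butyldimethylsilyl)oxy]-3-hydroxy-2,6,6,9-tetramethyltricyclo[5.4.0.0^{2,8}]undec-9-ene-4,11-dione; 20 (R)-2-methylbutanoic acid
Product: 21 (1R,2R,3S,5S,7S,8R)-5-[(tert-butyldimethylsilyl)oxy]-2,6,6,9-tetramethyl-4,11-dioxotricyclo[5.4.0.0^{2,8}]undec-9-en-3-yl (2R)-2-methylbutanoate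
Conditions: DCC, DMAP (cat.), CH2Cl2, 0 °C → rt
Reagents that add atoms: none
Why: Steglich esterification of the only free hydroxyl; carbodiimide activation with catalytic DMAP avoids a ketene and so should keep the α-stereocentre of the acid intact.

Step 14
Reactants: 21 (1R,2R,3S,5S,7S,8R)-5-[(tert-butyldimethylsilyl)oxy]-2,6,6,9-tetramethyl-4,11-dioxotricyclo[5.4.0.0^{2,8}]undec-9-en-3-yl (2R)-2-methylbutanoate
Product: 22 (1R,2R,3S,5S,7S,8R)-5-hydroxy-2,6,6,9-tetramethyl-4,11-dioxotricyclo[5.4.0.0^{2,8}]undec-9-en-3-yl (2R)-2-methylbutanoate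
Conditions: HF·pyridine, THF/pyridine, 0 °C → rt
Reagents that add atoms: none
Why: Fluoride-mediated desilylation under mildly acidic conditions, which should provoke neither acyl migration nor enolisation of the C4 ketone.

Step 15
Reactants: 22 (1R,2R,3S,5S,7S,8R)-5-hydroxy-2,6,6,9-tetramethyl-4,11-dioxotricyclo[5.4.0.0^{2,8}]undec-9-en-3-yl (2R)-2-methylbutanoate
Product: 23 (1R,2R,3S,4R,5S,7S,8R)-4,5-dihydroxy-2,6,6,9-tetramethyl-11-oxotricyclo[5.4.0.0^{2,8}]undec-9-en-3-yl (2R)-2-methylbutanoate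
Conditions: Me4NBH(OAc)3, MeCN/AcOH, −20 °C
Reagents that add atoms: none
Why: Hydroxyl-directed triacetoxyborohydride reduction (Saksena–Evans reduction): the borohydride bound to the C5 oxygen delivers hydride to the C4 carbonyl on its own face, so the new C4 hydroxyl is trans to the C5 hydroxyl and cis to the C3 ester, while the enone, which has no directing hydroxyl, is not reduced.

Step 16
Reactants: 23 (1R,2R,3S,4R,5S,7S,8R)-4,5-dihydroxy-2,6,6,9-tetramethyl-11-oxotricyclo[5.4.0.0^{2,8}]undec-9-en-3-yl (2R)-2-methylbutanoate; 24 angelic acid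
Product: 25 (1R,2R,3S,4R,5S,7S,8R)-5-hydroxy-2,6,6,9-tetramethyl-3-{[(2R)-2-methylbutanoyl]oxy}-11-oxotricyclo[5.4.0.0^{2,8}]undec-9-en-4-yl (2Z)-2-methylbut-2-enoate
Conditions: 24, 2,4,6-trichlorobenzoyl chloride, Et3N, toluene, rt; then 23, 60 °C
Reagents that add atoms: none
Why: Yamaguchi esterification with the preformed mixed anhydride should acylate the C4 hydroxyl in preference to the neopentyl C5 hydroxyl next to the quaternary C6, and leaving out DMAP limits isomerisation of the angelate to the tiglate.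

Compound list
1 | (S)-pantolactone, (3S)-3-hydroxy-4,4-dimethyloxolan-2-one | O=C1OCC(C)(C)[C@@H]1O | starting material
2 | (3S)-3-[(tert-butyldimethylsilyl)oxy]-4,4-dimethyloxolan-2-one | O=C1OCC(C)(C)[C@@H]1O[Si](C)(C)C(C)(C)C | intermediate
3 | (2S)-2-[(tert-butyldimethylsilyl)oxy]-4-hydroxy-N-methoxy-N,3,3-trimethylbutanamide | CON(C)C(=O)[C@@H](O[Si](C)(C)C(C)(C)C)C(C)(C)CO | intermediate
4 | (2S)-2-[(tert-butyldimethylsilyl)oxy]-N-methoxy-N,3,3-trimethyl-4-oxobutanamide | CON(C)C(=O)[C@@H](O[Si](C)(C)C(C)(C)C)C(C)(C)C=O | intermediate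
5 | 1-(triphenylphosphoranylidene)propan-2-one | CC(=O)C=P(c1ccccc1)(c1ccccc1)c1ccccc1 | starting material
6 | (2S,4E)-2-[(tert-butyldimethylsilyl)oxy]-N-methoxy-N,3,3-trimethyl-6-oxohept-4-enamide | CON(C)C(=O)[C@@H](O[Si](C)(C)C(C)(C)C)C(C)(C)/C=C/C(C)=O | intermediate
7 | (2S,4E)-2,6-bis[(tert-butyldimethylsilyl)oxy]-N-methoxy-N,3,3-trimethylhepta-4,6-dienamide | CON(C)C(=O)[C@@H](O[Si](C)(C)C(C)(C)C)C(C)(C)/C=C/C(=C)O[Si](C)(C)C(C)(C)C | intermediate
8 | (E)-pent-3-en-2-one | C/C=C/C(C)=O | starting material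
9 | (2S)-3-[(1R,5R,6S)-6-acetyl-3-[(tert-butyldimethylsilyl)oxy]-5-methylcyclohex-2-en-1-yl]-2-[(tert-butyldimethylsilyl)oxy]-N-methoxy-N,3-dimethylbutanamide (side chain and acetyl cis, methyl trans to acetyl) | CON(C)C(=O)[C@@H](O[Si](C)(C)C(C)(C)C)C(C)(C)[C@@H]1C=C(O[Si](C)(C)C(C)(C)C)C[C@@H](C)[C@@H]1C(C)=O | intermediate
10 | (2S)-2-[(tert-butyldimethylsilyl)oxy]-3-[(1S,5R,6S)-3-[(tert-butyldimethylsilyl)oxy]-5-methyl-6-(prop-1-en-2-yl)cyclohex-2-en-1-yl]-N-methoxy-N,3-dimethylbutanamide | CON(C)C(=O)[C@@H](O[Si](C)(C)C(C)(C)C)C(C)(C)[C@@H]1C=C(O[Si](C)(C)C(C)(C)C)C[C@@H](C)[C@@H]1C(C)=C | intermediate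
11 | tetrabutylammonium C1 enolate of the cyclohexanone released from 10 (not isolated) | CON(C)C(=O)[C@@H](O[Si](C)(C)C(C)(C)C)C(C)(C)[C@@H]1C=C([O-])C[C@@H](C)[C@@H]1C(C)=C.CCCC[N+](CCCC)(CCCC)CCCC | intermediate
12 | (2S,3aR,4S,5R)-2-[(tert-butyldimethylsilyl)oxy]-1-hydroxy-3,3,5-trimethyl-4-(prop-1-en-2-yl)-2,3,3a,4,5,6-hexahydro-7H-inden-7-one; C4 enol of the bicyclic 4,11-dione, C7–H trans to the C5 silyl ether, isopropenyl cis to C6 on ring A, C9 methyl trans to isopropenyl | OC=1[C@@H](O[Si](C)(C)C(C)(C)C)C(C)(C)[C@@H]2C=1C(=O)C[C@@H](C)[C@@H]2C(C)=C | intermediate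
13 | cyclobutanol photoadduct (not isolated): skeleton of 14 with an additional C1–C4 bond and a tertiary hydroxyl at C4 (bicyclo[2.2.0]hexane core C1–C2–C3–C4 / C1–C2–C8–C7) | O[C@@]15[C@@H](O[Si](C)(C)C(C)(C)C)C(C)(C)[C@@H]2[C@]53C(=O)C[C@@H](C)[C@@H]2[C@@]3(C)C1 | intermediate
14 | (1R,2R,5S,7S,8S,9R)-5-[(tert-butyldimethylsilyl)oxy]-2,6,6,9-tetramethyltricyclo[5.4.0.0^{2,8}]undecane-4,11-dione | O=C1[C@@H](O[Si](C)(C)C(C)(C)C)C(C)(C)[C@@H]2[C@H]3C(=O)C[C@@H](C)[C@@H]2[C@@]3(C)C1 | intermediate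
15 | (1R,2R,5S,7S,8R)-5-[(tert-butyldimethylsilyl)oxy]-2,6,6,9-tetramethyltricyclo[5.4.0.0^{2,8}]undec-9-ene-4,11-dione | O=C1[C@@H](O[Si](C)(C)C(C)(C)C)C(C)(C)[C@@H]2[C@H]3C(=O)C=C(C)[C@@H]2[C@@]3(C)C1 | intermediate
16 | (1R,2S,5S,7S,8R)-5-[(tert-butyldimethylsilyl)oxy]-2,6,6,9-tetramethyl-4-[(trimethylsilyl)oxy]tricyclo[5.4.0.0^{2,8}]undeca-3,9-dien-11-one | C[Si](C)(C)OC=1[C@@H](O[Si](C)(C)C(C)(C)C)C(C)(C)[C@@H]2[C@H]3C(=O)C=C(C)[C@@H]2[C@@]3(C)C=1 | intermediate
17 | 3,4-epoxide of 16 (not isolated), oxirane on the face anti to the C5 silyl ether | C[Si](C)(C)O[C@@]14[C@@H](O[Si](C)(C)C(C)(C)C)C(C)(C)[C@@H]2[C@H]3C(=O)C=C(C)[C@@H]2[C@@]3(C)[C@@H]1O4 | intermediate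
18 | (1R,2R,3S,5S,7S,8R)-5-[(tert-butyldimethylsilyl)oxy]-2,6,6,9-tetramethyl-3-[(trimethylsilyl)oxy]tricyclo[5.4.0.0^{2,8}]undec-9-ene-4,11-dione (not isolated) | O=C1[C@@H](O[Si](C)(C)C(C)(C)C)C(C)(C)[C@@H]2[C@H]3C(=O)C=C(C)[C@@H]2[C@@]3(C)[C@@H]1O[Si](C)(C)C | intermediate
19 | (1R,2R,3S,5S,7S,8R)-5-[(tert-butyldimethylsilyl)oxy]-3-hydroxy-2,6,6,9-tetramethyltricyclo[5.4.0.0^{2,8}]undec-9-ene-4,11-dione | O=C1[C@@H](O[Si](C)(C)C(C)(C)C)C(C)(C)[C@@H]2[C@H]3C(=O)C=C(C)[C@@H]2[C@@]3(C)[C@@H]1O | intermediate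
20 | (R)-2-methylbutanoic acid | CC[C@@H](C)C(=O)O | starting material
21 | (1R,2R,3S,5S,7S,8R)-5-[(tert-butyldimethylsilyl)oxy]-2,6,6,9-tetramethyl-4,11-dioxotricyclo[5.4.0.0^{2,8}]undec-9-en-3-yl (2R)-2-methylbutanoate | O=C1[C@@H](O[Si](C)(C)C(C)(C)C)C(C)(C)[C@@H]2[C@H]3C(=O)C=C(C)[C@@H]2[C@@]3(C)[C@@H]1OC(=O)[C@H](C)CC | intermediate
22 | (1R,2R,3S,5S,7S,8R)-5-hydroxy-2,6,6,9-tetramethyl-4,11-dioxotricyclo[5.4.0.0^{2,8}]undec-9-en-3-yl (2R)-2-methylbutanoate | O=C1[C@@H](O)C(C)(C)[C@@H]2[C@H]3C(=O)C=C(C)[C@@H]2[C@@]3(C)[C@@H]1OC(=O)[C@H](C)CC | intermediate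
23 | (1R,2R,3S,4R,5S,7S,8R)-4,5-dihydroxy-2,6,6,9-tetramethyl-11-oxotricyclo[5.4.0.0^{2,8}]undec-9-en-3-yl (2R)-2-methylbutanoate | O[C@@H]1[C@@H](O)C(C)(C)[C@@H]2[C@H]3C(=O)C=C(C)[C@@H]2[C@@]3(C)[C@@H]1OC(=O)[C@H](C)CC | intermediate
24 | angelic acid, (Z)-2-methylbut-2-enoic acid | C/C=C(/C)C(=O)O | starting material
25 | (1R,2R,3S,4R,5S,7S,8R)-5-hydroxy-2,6,6,9-tetramethyl-3-{[(2R)-2-methylbutanoyl]oxy}-11-oxotricyclo[5.4.0.0^{2,8}]undec-9-en-4-yl (2Z)-2-methylbut-2-enoate | C/C=C(/C)C(=O)O[C@@H]1[C@@H](O)C(C)(C)[C@@H]2[C@H]3C(=O)C=C(C)[C@@H]2[C@@]3(C)[C@@H]1OC(=O)[C@H](C)CC | target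

Total step count: 16. Longest linear sequence: 16 steps (from 1; compounds 5, 8, 20 and 24 are purchased).

Steps most likely to fail

Step 9. The cycloaddition may be inefficient because the C3–C4 diradical reverts, the alkene may add across the C1=C11 enol instead of C1=C4, and the cyclobutanol may open sluggishly or along the C3–C4 bond because the C11 carbonyl cannot stabilise a bridgehead carbanion well. The fallback sets out from 12 and returns at 14; it fixes the chromophore and separates cycloaddition from fragmentation. Compound 12 is O-acetylated (Ac2O, Et3N, DMAP cat., CH2Cl2, 0 °C) and the C4 enol acetate F1 is separated from its C11 isomer, which is returned to 12 with K2CO3 in MeOH. Irradiation of this β-acyloxy enone (Pyrex, MeCN, 15 °C) is an enone–alkene [2+2] photocycloaddition that can engage only C1=C4 and should give the cyclobutyl acetate F2. K2CO3 in MeOH at 0 °C then removes the acetate, and the alkoxide formed in this way opens the C1–C4 bond to give 14.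

Step 6. The β-methyl enone and the hindered diene terminus may react slowly, the Lewis acid may divert the silyloxy diene into a stepwise Mukaiyama–Michael path with loss of endo control, and the catalyst may give poor facial selectivity. The fallback sets out from 7 and returns at 9; it replaces catalyst control by a covalently bound auxiliary. Diene 7 is combined with (R)-4-benzyl-3-[(E)-but-2-enoyl]oxazolidin-2-one and Me2AlCl (CH2Cl2, −78 °C); the chelated s-cis imide shields the Cα-Si face, so the endo adduct should be the imide F3 with the same ring configuration as 9. LiSEt (THF, 0 °C) cleaves the auxiliary to give the S-ethyl thioester F4, and Me2CuLi (Et2O, −40 °C), which leaves the Weinreb amide and the silyl enol ether alone, converts it into the methyl ketone 9.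

Step 11. The lithium enolate at C3/C4 may open the cyclobutane by retro-Michael cleavage of C1–C2 or C2–C8 before it is silylated, or deprotonation may stray to C5 or to the enone γ-position. The fallback sets out from 15 and returns at 25; it avoids any enolate at C4. NaBH4 (MeOH/CH2Cl2, −40 °C) should reduce the α-silyloxy ketone faster than the hindered enone, hydride arriving anti to the silyl ether, to give the C4 alcohol F5 (hydroxyl cis to the C5 silyl ether). Syn-dehydration with the Burgess reagent (methyl N-(triethylammoniosulfonyl)carbamate, benzene, 50 °C) can take only a C3 hydrogen, because the C5 hydrogen is anti to the leaving group, and gives the C3=C4 alkene F6. OsO4 (cat.) with NMO dihydroxylates it anti to the allylic silyl ether to the cis-diol F7. Esterification with 20 (DCC, DMAP) at the hydroxyl remote from the silyl ether gives the C3 mono-ester F8, angeloylation with 24 under the conditions of step 16 gives the silyl-protected diester F9, and HF·pyridine removes the silyl group to give 25.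

Further compounds
F1 | step 9 | C4 enol acetate of 12 | CC(=O)OC=1[C@@H](O[Si](C)(C)C(C)(C)C)C(C)(C)[C@@H]2C=1C(=O)C[C@@H](C)[C@@H]2C(C)=C
F2 | step 9 | cyclobutyl acetate photoadduct (O-acetyl derivative of 13) | CC(=O)O[C@@]15[C@@H](O[Si](C)(C)C(C)(C)C)C(C)(C)[C@@H]2[C@]53C(=O)C[C@@H](C)[C@@H]2[C@@]3(C)C1
F3 | step 6 | Diels–Alder adduct carrying the (R)-4-benzyl-2-oxooxazolidin-3-ylcarbonyl group in place of the acetyl group of 9 | CON(C)C(=O)[C@@H](O[Si](C)(C)C(C)(C)C)C(C)(C)[C@@H]1C=C(O[Si](C)(C)C(C)(C)C)C[C@@H](C)[C@@H]1C(=O)N2[C@H](Cc3ccccc3)COC2=O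
F4 | step 6 | S-ethyl thioester corresponding to 9 | CON(C)C(=O)[C@@H](O[Si](C)(C)C(C)(C)C)C(C)(C)[C@@H]1C=C(O[Si](C)(C)C(C)(C)C)C[C@@H](C)[C@@H]1C(=O)SCC
F5 | step 11 | C4 alcohol from 15, hydroxyl cis to the C5 silyl ether | O[C@H]1[C@@H](O[Si](C)(C)C(C)(C)C)C(C)(C)[C@@H]2[C@H]3C(=O)C=C(C)[C@@H]2[C@@]3(C)C1
F6 | step 11 | C3=C4 alkene, 5-silyloxy-2,6,6,9-tetramethyltricyclo[5.4.0.0^{2,8}]undeca-3,9-dien-11-one | C=1[C@@H](O[Si](C)(C)C(C)(C)C)C(C)(C)[C@@H]2[C@H]3C(=O)C=C(C)[C@@H]2[C@@]3(C)C=1
F7 | step 11 | C3,C4 cis-diol, both hydroxyls trans to the C5 silyl ether | O[C@@H]1[C@@H](O[Si](C)(C)C(C)(C)C)C(C)(C)[C@@H]2[C@H]3C(=O)C=C(C)[C@@H]2[C@@]3(C)[C@@H]1O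
F8 | step 11 | C3 (2R)-2-methylbutanoate of F7 | O[C@@H]1[C@@H](O[Si](C)(C)C(C)(C)C)C(C)(C)[C@@H]2[C@H]3C(=O)C=C(C)[C@@H]2[C@@]3(C)[C@@H]1OC(=O)[C@H](C)CC
F9 | step 11 | C5 silyl ether of 25 | C/C=C(/C)C(=O)O[C@@H]1[C@@H](O[Si](C)(C)C(C)(C)C)C(C)(C)[C@@H]2[C@H]3C(=O)C=C(C)[C@@H]2[C@@]3(C)[C@@H]1OC(=O)[C@H](C)CC
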